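The ratio of the summed constants of the two steps that consume first product to the constant of the step that makes it, κ = 0.241, is the selectivity factor of these flasks.

| setting | grey | violet | ochre | blue |
|---|---|---|---|---|
| substrate | 0.050 M | 0.050 M (fed, over 50.0 h) | 0.050 M | 0.050 M |
| coupling partner | 0.0900 M | 0.0900 M | 0.0900 M (fed, over 50.0 h) | 0.0900 M |
| time | 50 h | 50 h | 50 h |  |
| remark | a closed flask charged with all of it at once and left for 50 h | a stirred flask in which substrate is dosed at a steady rate over 50.0 h without added volume, worked up at 50 h | a stirred flask in which coupling partner is dosed at a steady rate over 50.0 h without added volume, worked up at 50 h | one stirred flow tank at steady state, fed with the mixture as stated, mean residence time 50 h |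

    substrate + coupling partner → first product + by-product (k1 = 1.6 × 10⁻⁴ M⁻¹ s⁻¹)
    coupling partner + first product → double product + by-product (k2 = 9.6 × 10⁻⁶ M⁻¹ s⁻¹)
    coupling partner + first product → over-reaction product (k3 = 2.9 × 10⁻⁵ M⁻¹ s⁻¹)

- the stated concentrations are those of everything mixed, before any reaction; amounts are the same in each set-up
- the feed brings no volume worth counting
- run time (grey): 50 h

- order of the set-ups by the amount of first product at the outlet or at the end, in percent of the substrate put in, highest first (grey / violet / ochre / blue)
- amount of first product at the outlet or at the end, in percent of the substrate put in, grey
- amount of first product at the outlet or at the end, in percent of the substrate put in, violet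
- amount of first product at the outlet or at the end, in percent of the substrate put in, ochre
- amount of first product at the outlet or at the end, in percent of the substrate put in, blue

Every step is first order in coupling partner, so [coupling partner] divides out of the ratio of rates. It sets the clock, not the branching. In grey and ochre, where substrate is not fed, x is the fraction of substrate left and m the fraction present as first product:

d m / d x = −1 + κ m / x, so m = (x^κ − x) / (1 − κ)

This curve peaks at x = 15.4%. In grey, each substrate consumed has cost at least one and at most two coupling partner. Integrating the second-order rate with these two limits gives:

17.0% < x < 30.7%

The peak lies at smaller x than this range, so m rises as x falls across it, and the curve brackets grey: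

58.6% < m < 63.5%

For blue, the tank balances give m = x(1 − x) / (x + κ(1 − x)), with a ceiling at any conversion of:

m = 1 / (1 + √κ)^2 = 45.0%

That ceiling is lower than the floor of grey. Violet leaves the curve, and the clock of ochre stays beyond this hand reckoning.

The forecast gives grey > ochre > violet > blue, with 63.3% for grey, 47% for violet, 52.5% for ochre and 44% for blue, and holds that the “flow tank does worst because it runs at outlet concentrations”. Its grey value lies inside the bracket, and its blue value lies under the ceiling.

The simulation gives grey > ochre > violet > blue, with 63.3% for grey, 46.7% for violet, 52.8% for ochre and 44.1% for blue.

Grey holds 18.9% substrate at the end, inside the range for x, and the curve turns that reading into 63.3% first product. The neighbour of grey, charged with 0.036 M of coupling partner for the same time, holds less coupling partner than grey and has the same κ. That neighbour flask ends with 54.9% substrate, the curve gives 41.7%, and its first product reads 41.7%.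

Its constants were drawn at random within sensible limits; the result is computed.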